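**Retrosynthetic overview**
- Numbering: O1, C2, C3, C3a, C4 to C7, C7a of the 2,3-dihydrobenzofuran. Ring A is the benzo ring, ring B the dihydrofuran ring, ring C the syringyl ring. The target is the trans 2S,3S isomer.
- Endgame: the ring C phenol is unmasked last (MOM ether). The E-propenyl chain on C5 comes from a C5 nitrile by way of the aldehyde (Julia-Kocienski olefination).
- Key disconnection: ring B is cut at O1-C7a and at C3-C3a. This leads back to an (S)-1-arylallyl alcohol (O1, C2, C3, with the vinyl CH2 as the future C3 methyl group) and to 4-fluoro-3-iodo-5-methoxybenzonitrile (ring A).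
- Enabling feature: in ring A, C7a is para to C5 and ortho to C3a. An acceptor on C5 (the nitrile that later becomes the propenyl chain) makes a C7a-F bond an SNAr site, and an iodine on C3a then gives an aryl radical within 5-exo reach of the vinyl group next to C2.
- Ring order: rings A and C are bought; ring B is the only ring made (step 5). C2 is set in step 2 by catalyst control and C3 in step 5 by substrate control.

Key step: step 5

Assumption: divinylzinc is taken from a separately prepared, salt-free stock solution and is treated as a reagent.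

Step 1
Reactants: 1 syringaldehyde (4-hydroxy-3,5-dimethoxybenzaldehyde)
Product: 2 3,5-dimethoxy-4-(methoxymethoxy)benzaldehyde
Conditions: MOMCl, i-Pr2NEt, CH2Cl2, 0 °C to rt
Reagents that add atoms: chloromethyl methyl ether, COCCl
Why: Williamson-type O-alkylation of the phenol with the reactive alpha-chloro ether masks it as an acetal that should survive organozinc, alkoxide, radical, hydride and amide-base conditions and leaves under mild acid.

Step 2
Reactants: 2 3,5-dimethoxy-4-(methoxymethoxy)benzaldehyde
Product: 3 (S)-1-[3,5-dimethoxy-4-(methoxymethoxy)phenyl]prop-2-en-1-ol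
Conditions: Zn(CH=CH2)2, (-)-MIB (10 mol %), PhMe, 0 °C; aq NH4Cl
Reagents that add atoms: divinylzinc, C=C[Zn]C=C
Why: Amino-alcohol-catalysed enantioselective 1,2-addition of an alkenylzinc reagent to an aromatic aldehyde, in which the zinc alkoxide of (-)-MIB should deliver the vinyl group to the Si face and so set the S configuration of the carbinol carbon, the future C2.

Step 3
Reactants: 4 5-iodovanillin (4-hydroxy-3-iodo-5-methoxybenzaldehyde)
Product: 5 4-hydroxy-3-iodo-5-methoxybenzonitrile
Conditions: NH2OH·HCl, DMSO, 100 °C
Reagents that add atoms: hydroxylamine hydrochloride, Cl.NO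
Why: One-pot aldehyde-to-nitrile conversion (condensation with hydroxylamine and thermal dehydration) replaces the formyl group by an acceptor that the alkoxide of step 5 can neither add to irreversibly nor reduce, and phenol and aryl iodide are inert to it.

Step 4
Reactants: 5 4-hydroxy-3-iodo-5-methoxybenzonitrile
Product: 6 4-fluoro-3-iodo-5-methoxybenzonitrile
Conditions: PhenoFluor, CsF, PhMe, 110 °C
Reagents that add atoms: PhenoFluor (1,3-bis(2,6-diisopropylphenyl)-2,2-difluoro-2,3-dihydro-1H-imidazole), FC1(F)N(C=CN1c1c(C(C)C)cccc1C(C)C)c1c(C(C)C)cccc1C(C)C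
Why: Deoxyfluorination of a phenol by concerted nucleophilic aromatic substitution at the activated C-O carbon, which is fastest for electron-poor phenols such as this para-cyanophenol and does not touch the C-I bond.

Step 5
Reactants: 3 (S)-1-[3,5-dimethoxy-4-(methoxymethoxy)phenyl]prop-2-en-1-ol; 6 4-fluoro-3-iodo-5-methoxybenzonitrile
Product: 9 (2S,3S)-2-[3,5-dimethoxy-4-(methoxymethoxy)phenyl]-7-methoxy-3-methyl-2,3-dihydrobenzofuran-5-carbonitrile, via sodium alkoxide 7 (not isolated), via iodoaryl allyl ether 8 (not isolated)
Conditions: NaH (0.98 equiv), DMF, 0 °C; 6, 0 to 40 °C; then, in the same flask, PhMe, (Me3Si)3SiH, Et3B, air, rt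
Reagents that add atoms: none
Why: Alkoxide 7 adds to C7a of 6, whose fluoride is para to the C5 nitrile, and loss of fluoride from the cyano-stabilised anionic sigma-adduct makes the O1-C7a bond of ether 8 (SNAr etherification is the closest known type for this half), while C2 is untouched and keeps its S configuration. The silyl radical then abstracts the iodine on C3a and the aryl sigma-radical adds to the internal vinyl carbon, which makes the C3-C3a bond and closes ring B in the 5-exo-trig mode, after which the primary radical takes hydrogen from the silane and becomes the C3 methyl group (reductive aryl-radical cyclisation of an ortho-haloaryl allyl ether is the closest known type for this half). The new stereocentre C3 is controlled by C2: in the chair-like 5-exo transition state the ring C aryl group on C2 lies pseudo-equatorial and therefore trans to the developing CH2 radical, which should give the 2S,3S isomer as the main product. The first half needs attack at C-F and not at C-I or at the nitrile, which the para-cyano activation and the much better leaving ability of fluoride in addition-elimination secure, and the slight deficit of base protects the doubly activated C2-H of 8. The second half needs iodine abstraction to outrun silyl-radical addition to the vinyl group, and 5-exo closure to outrun 6-endo closure, attack on ring C and later neophyl-type ring expansion, which the weak C-I bond, the very fast cyclisation of ortho-allyloxyaryl radicals and a normal silane concentration secure.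

Step 6
Reactants: 9 (2S,3S)-2-[3,5-dimethoxy-4-(methoxymethoxy)phenyl]-7-methoxy-3-methyl-2,3-dihydrobenzofuran-5-carbonitrile
Product: 10 (2S,3S)-2-[3,5-dimethoxy-4-(methoxymethoxy)phenyl]-7-methoxy-3-methyl-2,3-dihydrobenzofuran-5-carbaldehyde
Conditions: i-Bu2AlH, PhMe, -78 °C; then aq potassium sodium tartrate
Reagents that add atoms: water, O
Why: Partial reduction of an aryl nitrile, in which i-Bu2AlH transfers a single hydride at low temperature and aqueous work-up releases the aldehyde, leaves the acetal, the aryl ethers and both stereocentres untouched.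

Step 7
Reactants: 10 (2S,3S)-2-[3,5-dimethoxy-4-(methoxymethoxy)phenyl]-7-methoxy-3-methyl-2,3-dihydrobenzofuran-5-carbaldehyde
Product: 11 (2S,3S)-2-[3,5-dimethoxy-4-(methoxymethoxy)phenyl]-7-methoxy-3-methyl-5-[(E)-prop-1-enyl]-2,3-dihydrobenzofuran
Conditions: 5-(ethylsulfonyl)-1-phenyl-1H-tetrazole, KN(SiMe3)2, DME, -60 °C; then 10, -60 °C to rt
Reagents that add atoms: 5-(ethylsulfonyl)-1-phenyl-1H-tetrazole, CCS(=O)(=O)c1nnnn1-c1ccccc1
Why: Julia-Kocienski olefination of an aromatic aldehyde with the metalated ethyl phenyltetrazolyl sulfone should give mainly the E-propenyl group, and neither C2-H nor C3-H is acidic enough to be touched by the amide base at low temperature.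

Step 8
Reactants: 11 (2S,3S)-2-[3,5-dimethoxy-4-(methoxymethoxy)phenyl]-7-methoxy-3-methyl-5-[(E)-prop-1-enyl]-2,3-dihydrobenzofuran
Product: 12 odoratisol A
Conditions: HCl (cat.), MeOH, THF, 40 °C
Reagents that add atoms: none
Why: Acid-catalysed acetal exchange with methanol removes the phenolic MOM group under conditions too mild to add to the styrene-type double bond, and if ring B opened reversibly at the benzylic C2-O1 bond it would reclose to the more stable trans isomer with C3 untouched.

**Compound list**
1 | syringaldehyde | O=Cc1cc(OC)c(O)c(OC)c1 | starting material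
2 | 3,5-dimethoxy-4-(methoxymethoxy)benzaldehyde | O=Cc1cc(OC)c(OCOC)c(OC)c1 | intermediate
3 | (S)-1-[3,5-dimethoxy-4-(methoxymethoxy)phenyl]prop-2-en-1-ol | C=C[C@H](O)c1cc(OC)c(OCOC)c(OC)c1 | intermediate
4 | 5-iodovanillin | O=Cc1cc(I)c(O)c(OC)c1 | starting material
5 | 4-hydroxy-3-iodo-5-methoxybenzonitrile | N#Cc1cc(I)c(O)c(OC)c1 | intermediate
6 | 4-fluoro-3-iodo-5-methoxybenzonitrile | N#Cc1cc(I)c(F)c(OC)c1 | intermediate
7 | sodium (S)-1-[3,5-dimethoxy-4-(methoxymethoxy)phenyl]prop-2-en-1-olate | C=C[C@H]([O-])c1cc(OC)c(OCOC)c(OC)c1.[Na+] | intermediate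
8 | (S)-4-({1-[3,5-dimethoxy-4-(methoxymethoxy)phenyl]prop-2-en-1-yl}oxy)-3-iodo-5-methoxybenzonitrile | C=C[C@H](Oc1c(I)cc(C#N)cc1OC)c1cc(OC)c(OCOC)c(OC)c1 | intermediate
9 | (2S,3S)-2-[3,5-dimethoxy-4-(methoxymethoxy)phenyl]-7-methoxy-3-methyl-2,3-dihydrobenzofuran-5-carbonitrile | N#Cc1cc(OC)c2c(c1)[C@H](C)[C@@H](c1cc(OC)c(OCOC)c(OC)c1)O2 | intermediate
10 | (2S,3S)-2-[3,5-dimethoxy-4-(methoxymethoxy)phenyl]-7-methoxy-3-methyl-2,3-dihydrobenzofuran-5-carbaldehyde | O=Cc1cc(OC)c2c(c1)[C@H](C)[C@@H](c1cc(OC)c(OCOC)c(OC)c1)O2 | intermediate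
11 | (2S,3S)-2-[3,5-dimethoxy-4-(methoxymethoxy)phenyl]-7-methoxy-3-methyl-5-[(E)-prop-1-enyl]-2,3-dihydrobenzofuran | C/C=C/c1cc(OC)c2c(c1)[C@H](C)[C@@H](c1cc(OC)c(OCOC)c(OC)c1)O2 | intermediate
12 | odoratisol A | C/C=C/c1cc(OC)c2c(c1)[C@H](C)[C@@H](c1cc(OC)c(O)c(OC)c1)O2 | target

**Step count**
- Total step count: 8.
- Longest linear sequence: 6 steps (1, 2, 5, 6, 7, 8 or 3, 4, 5, 6, 7, 8).

**Steps most likely to fail**

Step 5.
- Risk: addition of the hindered secondary alkoxide to the doubly ortho-substituted C7a may be slow. That would leave time for base-induced migration of the double bond or loss of configuration at C2. The ring closure may also be incompletely trans selective.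
- Fallback: it sets out from 2 and 5, comes back at 8 and then 9, and forms the O1-C2 bond in place of the O1-C7a bond. Horner-Wadsworth-Emmons reaction of 2 with triethyl phosphonoacetate (NaH, THF) gives ethyl (E)-3-[3,5-dimethoxy-4-(methoxymethoxy)phenyl]acrylate F1. Reduction with i-Bu2AlH gives (E)-3-[3,5-dimethoxy-4-(methoxymethoxy)phenyl]prop-2-en-1-ol F2, and methyl chloroformate with pyridine gives (E)-3-[3,5-dimethoxy-4-(methoxymethoxy)phenyl]allyl methyl carbonate F3. Phenol 5 and NaH give sodium 4-cyano-2-iodo-6-methoxyphenolate F4. Iridium-catalysed asymmetric allylic etherification of F3 with F4 then gives the branched ether 8 ([Ir(cod)Cl]2, binaphthol-derived bis(1-phenylethyl)phosphoramidite, THF, with the ligand enantiomer chosen for the S product). Ether 8 is isolated and cyclised to 9 in a separate radical step with (Me3Si)3SiH and Et3B. This path does not need 6.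

Step 2.
- Risk: uncatalysed background addition of the vinylzinc reagent to the aldehyde may erode the enantioselectivity.
- Fallback: it sets out from 2 and comes back at 3. Vinylmagnesium bromide in THF gives racemic 1-[3,5-dimethoxy-4-(methoxymethoxy)phenyl]prop-2-en-1-ol F5. Kinetic resolution with immobilised Candida antarctica lipase B and vinyl acetate in MTBE acetylates the R enantiomer to (R)-1-[3,5-dimethoxy-4-(methoxymethoxy)phenyl]prop-2-en-1-yl acetate F6. The unreacted S alcohol 3 is separated by chromatography.

Step 7.
- Risk: the elimination stage of the olefination may be incompletely E selective with this electron-rich aromatic aldehyde.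
- Fallback: it sets out from 10 and comes back at 11. Wittig methylenation (MePPh3Br, KOt-Bu, THF) gives (2S,3S)-2-[3,5-dimethoxy-4-(methoxymethoxy)phenyl]-7-methoxy-3-methyl-5-vinyl-2,3-dihydrobenzofuran F7. Cross metathesis with excess (Z)-but-2-ene (second-generation Grubbs catalyst, CH2Cl2, 40 °C) gives the thermodynamically preferred E-propenyl compound 11.

**Further compounds**
F1 | step 5 | ethyl (E)-3-[3,5-dimethoxy-4-(methoxymethoxy)phenyl]acrylate | CCOC(=O)/C=C/c1cc(OC)c(OCOC)c(OC)c1
F2 | step 5 | (E)-3-[3,5-dimethoxy-4-(methoxymethoxy)phenyl]prop-2-en-1-ol | OC/C=C/c1cc(OC)c(OCOC)c(OC)c1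
F3 | step 5 | (E)-3-[3,5-dimethoxy-4-(methoxymethoxy)phenyl]allyl methyl carbonate | COC(=O)OC/C=C/c1cc(OC)c(OCOC)c(OC)c1
F4 | step 5 | sodium 4-cyano-2-iodo-6-methoxyphenolate | N#Cc1cc(I)c([O-])c(OC)c1.[Na+]
F5 | step 2 | racemic 1-[3,5-dimethoxy-4-(methoxymethoxy)phenyl]prop-2-en-1-ol | C=CC(O)c1cc(OC)c(OCOC)c(OC)c1
F6 | step 2 | (R)-1-[3,5-dimethoxy-4-(methoxymethoxy)phenyl]prop-2-en-1-yl acetate | C=C[C@@H](OC(C)=O)c1cc(OC)c(OCOC)c(OC)c1
F7 | step 7 | (2S,3S)-2-[3,5-dimethoxy-4-(methoxymethoxy)phenyl]-7-methoxy-3-methyl-5-vinyl-2,3-dihydrobenzofuran | C=Cc1cc(OC)c2c(c1)[C@H](C)[C@@H](c1cc(OC)c(OCOC)c(OC)c1)O2
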